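**Strategy.** The 14-membered ring is not closed head to tail. A 17-membered propargyl allyl ether, in which an oxygen links C2 to the (E)-allylic carbon on C15, is contracted by a [2,3]-Wittig rearrangement. In one operation this forms the C1–C2 ring bond, sets both ring-fusion stereocentres anti (the trans-lactone) and leaves the exocyclic C15 methylene. It exploits the C2(O)–C1(2-propenyl) homoallylic motif of the trans-fused α-methylene lactone, with the C3=C4 olefin carried as the acidifying alkyne. The precursor is assembled linearly from geranyl acetate by two catalytic propargylations (C10, C6) and closed by alkyne metathesis at C3≡C4.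

Key step: step 13

Remark (numbering): cembrane locants are used for all macrocycles: C1 (ring-fusion CH carrying C15), C2 (O–CH), C3=C4(Me), C5, C6 (OH), C7=C8(Me), C9, C10 (OAc), C11=C12(Me), C13, C14. CIP descriptors at C1/C2 change with the substituents along the route; the spatial arrangement does not.

Remark (assumption): (S)-TRIP is assumed to direct allenyl transfer to the Si face of (E)-enals. If this sense proves opposite, the antipode is used with no other change. The amide in step 13 is defined as the enantiomer that gives 20.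

Step 1
Reactants: 1 geranyl acetate
Product: 2 (2E,6E)-8-hydroxy-3,7-dimethylocta-2,6-dien-1-yl acetate
Conditions: SeO2 (cat.), t-BuOOH, salicylic acid (cat.), CH2Cl2, rt
Reagents that add atoms: tert-butyl hydroperoxide, CC(C)(C)OO (oxygen, relayed by catalytic selenium dioxide, O=[Se]=O)
Why: Riley allylic oxidation (ene reaction, then [2,3]-shift) should hydroxylate only the (E)-methyl of the electron-rich terminal olefin, the allylic acetate deactivating the 2,3-olefin; the (E)-CH2OH geometry is inherent to the mechanism.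

Step 2
Reactants: 2 (2E,6E)-8-hydroxy-3,7-dimethylocta-2,6-dien-1-yl acetate; 3 1-bromobut-2-yne
Product: 4 (2E,6E)-8-(but-2-yn-1-yloxy)-3,7-dimethylocta-2,6-dien-1-yl acetate
Conditions: Ag2O, CH2Cl2, rt, dark
Reagents that add atoms: 1-bromobut-2-yne (3), CC#CCBr
Why: Silver-oxide-promoted Williamson etherification of the primary allylic alcohol with a reactive propargylic bromide; the non-basic conditions leave the acetate and both olefin geometries untouched.

Step 3
Reactants: 4 (2E,6E)-8-(but-2-yn-1-yloxy)-3,7-dimethylocta-2,6-dien-1-yl acetate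
Product: 5 (2E,6E)-8-(but-2-yn-1-yloxy)-3,7-dimethylocta-2,6-dien-1-ol
Conditions: K2CO3 (cat.), MeOH, 0 °C → rt
Reagents that add atoms: none
Why: Base-catalysed transesterification (Zemplén-type methanolysis) removes the acetate; the ether and alkyne are inert.

Step 4
Reactants: 5 (2E,6E)-8-(but-2-yn-1-yloxy)-3,7-dimethylocta-2,6-dien-1-ol
Product: 6 (2E,6E)-8-(but-2-yn-1-yloxy)-3,7-dimethylocta-2,6-dienal
Conditions: MnO2, CH2Cl2, rt
Reagents that add atoms: none
Why: Manganese dioxide oxidation of the allylic alcohol should stop at the enal without E/Z isomerisation.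

Step 5
Reactants: 6 (2E,6E)-8-(but-2-yn-1-yloxy)-3,7-dimethylocta-2,6-dienal; 7 allenylboronic acid pinacol ester
Product: 8 (4S,5E,9E)-11-(but-2-yn-1-yloxy)-6,10-dimethylundeca-5,9-dien-1-yn-4-ol
Conditions: (S)-TRIP (10 mol %), 4 Å MS, toluene, 0 °C; aqueous work-up
Reagents that add atoms: allenylboronic acid pinacol ester (7), C=C=CB1OC(C)(C)C(C)(C)O1
Why: Chiral-phosphoric-acid-catalysed allenylboration (SE2' propargylation through a closed six-membered transition state with the acid hydrogen-bonded to a boronate oxygen); catalyst-controlled Si-face attack sets C10 as S.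

Step 6
Reactants: 8 (4S,5E,9E)-11-(but-2-yn-1-yloxy)-6,10-dimethylundeca-5,9-dien-1-yn-4-ol
Product: 9 triethyl{[(4S,5E,9E)-11-(but-2-yn-1-yloxy)-6,10-dimethylundeca-5,9-dien-1-yn-4-yl]oxy}silane
Conditions: TESCl, imidazole, CH2Cl2, 0 °C
Reagents that add atoms: chlorotriethylsilane, CC[Si](CC)(CC)Cl
Why: Standard silylation; the TES group is chosen so that C10 can later be unmasked in the presence of the C6 TBS ether.

Step 7
Reactants: 9 triethyl{[(4S,5E,9E)-11-(but-2-yn-1-yloxy)-6,10-dimethylundeca-5,9-dien-1-yn-4-yl]oxy}silane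
Product: 12 (2E,5S,6E,10E)-12-(but-2-yn-1-yloxy)-3,7,11-trimethyl-5-[(triethylsilyl)oxy]dodeca-2,6,10-trien-1-ol, via alkenyl(dimethyl)alane 10 (not isolated), via lithium butyl(dimethyl)alkenylaluminate 11 (not isolated)
Conditions: Me3Al, Cp2ZrCl2 (20 mol %), H2O (1 equiv), CH2Cl2, −20 °C; evaporate; n-BuLi, THF, −78 °C; (CH2O)n, −78 °C → rt; Rochelle salt
Reagents that add atoms: trimethylaluminium, C[Al](C)C; paraformaldehyde (as formaldehyde), C=O
Why: Zirconium-catalysed carboalumination (Negishi) adds Me–Al syn across the terminal alkyne with methyl on the internal carbon, which fixes the (E)-C7=C8 geometry, and the derived aluminate is hydroxymethylated with retention; the internal butynyl alkyne should react far more slowly.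

Step 8
Reactants: 12 (2E,5S,6E,10E)-12-(but-2-yn-1-yloxy)-3,7,11-trimethyl-5-[(triethylsilyl)oxy]dodeca-2,6,10-trien-1-ol
Product: 13 (2E,5S,6E,10E)-12-(but-2-yn-1-yloxy)-3,7,11-trimethyl-5-[(triethylsilyl)oxy]dodeca-2,6,10-trienal
Conditions: MnO2, CH2Cl2, rt
Reagents that add atoms: none
Why: Allylic oxidation with manganese dioxide; the silylated C10 carbinol cannot be oxidised.

Step 9
Reactants: 13 (2E,5S,6E,10E)-12-(but-2-yn-1-yloxy)-3,7,11-trimethyl-5-[(triethylsilyl)oxy]dodeca-2,6,10-trienal; 7 allenylboronic acid pinacol ester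
Product: 14 (4S,5E,8S,9E,13E)-15-(but-2-yn-1-yloxy)-6,10,14-trimethyl-8-[(triethylsilyl)oxy]pentadeca-5,9,13-trien-1-yn-4-ol
Conditions: (S)-TRIP (10 mol %), 4 Å MS, toluene, 0 °C; aqueous work-up
Reagents that add atoms: allenylboronic acid pinacol ester (7), C=C=CB1OC(C)(C)C(C)(C)O1
Why: Second chiral-phosphoric-acid-catalysed allenylboration with the same catalyst antipode; Si-face attack sets C6 as S under catalyst control, the C10 centre being too remote to interfere, and any minor enantiomer from step 5 is removed here as a diastereomer.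

Step 10
Reactants: 14 (4S,5E,8S,9E,13E)-15-(but-2-yn-1-yloxy)-6,10,14-trimethyl-8-[(triethylsilyl)oxy]pentadeca-5,9,13-trien-1-yn-4-ol
Product: 15 (4S,5E,8S,9E,13E)-15-(but-2-yn-1-yloxy)-4-[(tert-butyldimethylsilyl)oxy]-6,10,14-trimethyl-8-[(triethylsilyl)oxy]pentadeca-5,9,13-trien-1-yne
Conditions: TBSCl, imidazole, DMF, rt
Reagents that add atoms: tert-butylchlorodimethylsilane, CC(C)(C)[Si](C)(C)Cl
Why: Standard silylation; TBS at C6 is orthogonal to TES at C10 under mild acid.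

Step 11
Reactants: 15 (4S,5E,8S,9E,13E)-15-(but-2-yn-1-yloxy)-4-[(tert-butyldimethylsilyl)oxy]-6,10,14-trimethyl-8-[(triethylsilyl)oxy]pentadeca-5,9,13-trien-1-yne
Product: 17 (5S,6E,9S,10E,14E)-16-(but-2-yn-1-yloxy)-5-[(tert-butyldimethylsilyl)oxy]-7,11,15-trimethyl-9-[(triethylsilyl)oxy]hexadeca-6,10,14-trien-2-yne, via lithium acetylide 16 (not isolated)
Conditions: n-BuLi, THF, −78 °C; MeI, −78 → 0 °C
Reagents that add atoms: iodomethane, CI
Why: Acetylide alkylation caps the terminal alkyne with methyl so that both alkynes are of the type that alkyne metathesis handles best; the terminal C–H is by far the most acidic site.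

Step 12
Reactants: 17 (5S,6E,9S,10E,14E)-16-(but-2-yn-1-yloxy)-5-[(tert-butyldimethylsilyl)oxy]-7,11,15-trimethyl-9-[(triethylsilyl)oxy]hexadeca-6,10,14-trien-2-yne
Product: 18 (6S,7E,10S,11E,15E)-6-[(tert-butyldimethylsilyl)oxy]-8,12,16-trimethyl-10-[(triethylsilyl)oxy]-1-oxacycloheptadeca-7,11,15-trien-3-yne (ring: O–C2H2–C3≡C4–C5…C14–C1H=C15(Me)–C17H2–O)
Conditions: [Mo(≡CC6H4-4-OMe)(OSiPh3)3] (5 mol %), MS 5 Å, toluene (2 mM), rt → 60 °C
Reagents that add atoms: none
Why: Ring-closing alkyne metathesis joins the two methyl-capped alkynes into the unstrained 17-membered cycloalkyne, driven by sequestration of but-2-yne; olefins, silyl ethers and the propargylic ether are spectators and no stereocentre is touched.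

Step 13
Reactants: 18 (6S,7E,10S,11E,15E)-6-[(tert-butyldimethylsilyl)oxy]-8,12,16-trimethyl-10-[(triethylsilyl)oxy]-1-oxacycloheptadeca-7,11,15-trien-3-yne
Product: 20 (1R,2R,6S,7E,10S,11E)-6-[(tert-butyldimethylsilyl)oxy]-8,12-dimethyl-1-(prop-1-en-2-yl)-10-[(triethylsilyl)oxy]cyclotetradeca-7,11-dien-3-yn-2-ol, via C2-lithiated ether 19 (not isolated)
Conditions: C₂-symmetric lithium bis(1-phenylethyl)amide (from the amine and n-BuLi; enantiomer chosen for the C1/C2 configuration of 20), THF, −78 → −25 °C; aq NH4Cl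
Reagents that add atoms: none
Why: The chiral lithium amide removes one of the two diastereotopic propargylic C2–H atoms (acidified by alkyne and oxygen, so C2 and not the allylic C17 is lithiated), and the α-oxy propargyl-lithium 19 rearranges at once by a concerted, suprafacial [2,3]-sigmatropic shift through a five-membered envelope (C2–O–C17–C15=C1), which makes the C1–C2 bond, cuts O–C17 and leaves C15=C17 as the exocyclic methylene. The closest known reaction type is the [2,3]-Wittig ring contraction of macrocyclic allyl propargyl ethers (17 → 14 atoms). The 14-membered carbocycle is closed by transannular C–C bond formation across the 17-membered ether, that is by ring contraction with extrusion of O, C17 and C15 from the ring, not by an end-to-end cyclisation. The relative configuration at C1/C2 (anti, later the trans ring fusion of the lactone) should follow from the (E)-geometry of the C1=C15 olefin together with the exo position of the alkynyl arm in the envelope; the absolute sense at both centres is set by the base, since C6 and C10 are too remote to direct. The step needs [2,3] over [1,2] shift, which low temperature favours, and rearrangement faster than epimerisation of the lithiated carbon, which is expected for propargylic ethers of this kind.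

Step 14
Reactants: 20 (1R,2R,6S,7E,10S,11E)-6-[(tert-butyldimethylsilyl)oxy]-8,12-dimethyl-1-(prop-1-en-2-yl)-10-[(triethylsilyl)oxy]cyclotetradeca-7,11-dien-3-yn-2-ol
Product: 21 (1S,2R,6S,7E,10S,11E)-6-[(tert-butyldimethylsilyl)oxy]-8,12-dimethyl-1-(2-methyloxiran-2-yl)-10-[(triethylsilyl)oxy]cyclotetradeca-7,11-dien-3-yn-2-ol (epimers at the oxirane carbon)
Conditions: VO(acac)2 (5 mol %), t-BuOOH (decane), CH2Cl2, rt
Reagents that add atoms: tert-butyl hydroperoxide, CC(C)(C)OO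
Why: Vanadium-catalysed hydroxyl-directed epoxidation: only the 1,1-disubstituted olefin is within reach of the C2 vanadate ester (homoallylic), the ring olefins carry silylated carbinols and the alkyne is inert; the new oxirane centre is erased in step 15.

Step 15
Reactants: 21 (1S,2R,6S,7E,10S,11E)-6-[(tert-butyldimethylsilyl)oxy]-8,12-dimethyl-1-(2-methyloxiran-2-yl)-10-[(triethylsilyl)oxy]cyclotetradeca-7,11-dien-3-yn-2-ol
Product: 22 (1R,2R,6S,7E,10S,11E)-6-[(tert-butyldimethylsilyl)oxy]-1-(3-hydroxyprop-1-en-2-yl)-8,12-dimethyl-10-[(triethylsilyl)oxy]cyclotetradeca-7,11-dien-3-yn-2-ol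
Conditions: LDA (excess), Et2O–THF, 0 °C → rt; aq NH4Cl
Reagents that add atoms: none
Why: Base-promoted isomerisation of an epoxide to an allylic alcohol (syn β-elimination): the amide takes a proton from the unhindered methyl group and not the tertiary C1–H, giving the 2-methylene-1,4-diol without touching C1 or C2.

Step 16
Reactants: 22 (1R,2R,6S,7E,10S,11E)-6-[(tert-butyldimethylsilyl)oxy]-1-(3-hydroxyprop-1-en-2-yl)-8,12-dimethyl-10-[(triethylsilyl)oxy]cyclotetradeca-7,11-dien-3-yn-2-ol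
Product: 24 (1R,2R,3Z,6S,7E,10S,11E)-6-[(tert-butyldimethylsilyl)oxy]-1-(3-hydroxyprop-1-en-2-yl)-4-iodo-8,12-dimethyl-10-[(triethylsilyl)oxy]cyclotetradeca-3,7,11-trien-2-ol, via cyclic alkenylaluminate 23 (not isolated)
Conditions: Red-Al, THF, 0 °C → rt; EtOAc; I2, −78 → 0 °C
Reagents that add atoms: iodine, II
Why: Alkoxide-directed trans-hydroalumination of the propargylic alcohol delivers hydride to C3 and aluminium to C4 in a five-membered chelate, and iodinolysis with retention gives the (Z)-iodoalkene in which C2 and C5 are trans; the isolated allylic alcohol is not reduced.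

Step 17
Reactants: 24 (1R,2R,3Z,6S,7E,10S,11E)-6-[(tert-butyldimethylsilyl)oxy]-1-(3-hydroxyprop-1-en-2-yl)-4-iodo-8,12-dimethyl-10-[(triethylsilyl)oxy]cyclotetradeca-3,7,11-trien-2-ol
Product: 25 (1R,2S,3E,6S,7E,10S,11E)-6-[(tert-butyldimethylsilyl)oxy]-1-(3-hydroxyprop-1-en-2-yl)-4,8,12-trimethyl-10-[(triethylsilyl)oxy]cyclotetradeca-3,7,11-trien-2-ol
Conditions: MeZnCl (excess), Pd(PPh3)4 (5 mol %), THF, rt → 45 °C
Reagents that add atoms: methylzinc chloride, C[Zn]Cl
Why: Negishi cross-coupling replaces iodine by methyl with retention of olefin geometry, completing the (E)-C3=C4 trisubstituted olefin; the free hydroxyls only consume extra organozinc.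

Step 18
Reactants: 25 (1R,2S,3E,6S,7E,10S,11E)-6-[(tert-butyldimethylsilyl)oxy]-1-(3-hydroxyprop-1-en-2-yl)-4,8,12-trimethyl-10-[(triethylsilyl)oxy]cyclotetradeca-3,7,11-trien-2-ol
Product: 28 (1R,2S,3E,6S,7E,10S,11E)-6-[(tert-butyldimethylsilyl)oxy]-10-[(triethylsilyl)oxy]cembra-3,7,11,15(17)-tetraen-16,2-olide, via hydroxy enal 26 (not isolated), via lactol 27 (not isolated)
Conditions: TEMPO (20 mol %), PhI(OAc)2, CH2Cl2, rt
Reagents that add atoms: none
Why: Oxoammonium (TEMPO/PhI(OAc)2) oxidation picks the primary allylic alcohol over the secondary C2 carbinol, the enal is captured as the five-membered lactol and oxidised on to the α-methylene-γ-lactone; the trans fusion is already fixed at C1/C2.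

Step 19
Reactants: 28 (1R,2S,3E,6S,7E,10S,11E)-6-[(tert-butyldimethylsilyl)oxy]-10-[(triethylsilyl)oxy]cembra-3,7,11,15(17)-tetraen-16,2-olide
Product: 29 (1R,2S,3E,6S,7E,10S,11E)-6-[(tert-butyldimethylsilyl)oxy]-10-hydroxycembra-3,7,11,15(17)-tetraen-16,2-olide
Conditions: PPTS (cat.), MeOH–CH2Cl2, 0 °C
Reagents that add atoms: none
Why: Acid-catalysed methanolysis cleaves the secondary TES ether much faster than the secondary TBS ether, and the lactone and olefins tolerate the mild acid.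

Step 20
Reactants: 29 (1R,2S,3E,6S,7E,10S,11E)-6-[(tert-butyldimethylsilyl)oxy]-10-hydroxycembra-3,7,11,15(17)-tetraen-16,2-olide
Product: 30 (1R,2S,3E,6S,7E,10S,11E)-10-acetoxy-6-[(tert-butyldimethylsilyl)oxy]cembra-3,7,11,15(17)-tetraen-16,2-olide
Conditions: Ac2O, pyridine, DMAP (cat.), CH2Cl2, 0 °C → rt
Reagents that add atoms: acetic anhydride, CC(=O)OC(C)=O
Why: Acylation of the only free hydroxyl; no stereocentre is involved.

Step 21
Reactants: 30 (1R,2S,3E,6S,7E,10S,11E)-10-acetoxy-6-[(tert-butyldimethylsilyl)oxy]cembra-3,7,11,15(17)-tetraen-16,2-olide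
Product: 31 (1R,2S,3E,6S,7E,10S,11E)-10-acetoxy-6-hydroxycembra-3,7,11,15(17)-tetraen-16,2-olide (CNP0406430.1)
Conditions: HF·pyridine, pyridine, THF, 0 °C → rt
Reagents that add atoms: none
Why: Buffered fluoride desilylation frees the C6 hydroxyl without acyl migration, acetate loss or conjugate addition to the α-methylene lactone.

**Compound list**

1 | geranyl acetate ((2E)-3,7-dimethylocta-2,6-dien-1-yl acetate) | CC(C)=CCC/C(C)=C/COC(C)=O | starting material
2 | (2E,6E)-8-hydroxy-3,7-dimethylocta-2,6-dien-1-yl acetate | OC/C(C)=C/CC/C(C)=C/COC(C)=O | intermediate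
3 | 1-bromobut-2-yne | CC#CCBr | starting material
4 | (2E,6E)-8-(but-2-yn-1-yloxy)-3,7-dimethylocta-2,6-dien-1-yl acetate | CC#CCOC/C(C)=C/CC/C(C)=C/COC(C)=O | intermediate
5 | (2E,6E)-8-(but-2-yn-1-yloxy)-3,7-dimethylocta-2,6-dien-1-ol | CC#CCOC/C(C)=C/CC/C(C)=C/CO | intermediate
6 | (2E,6E)-8-(but-2-yn-1-yloxy)-3,7-dimethylocta-2,6-dienal | CC#CCOC/C(C)=C/CC/C(C)=C/C=O | intermediate
7 | allenylboronic acid pinacol ester | C=C=CB1OC(C)(C)C(C)(C)O1 | starting material
8 | (4S,5E,9E)-11-(but-2-yn-1-yloxy)-6,10-dimethylundeca-5,9-dien-1-yn-4-ol | C#CC[C@H](O)/C=C(\C)CC/C=C(\C)COCC#CC | intermediate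
9 | triethyl{[(4S,5E,9E)-11-(but-2-yn-1-yloxy)-6,10-dimethylundeca-5,9-dien-1-yn-4-yl]oxy}silane | C#CC[C@H](O[Si](CC)(CC)CC)/C=C(\C)CC/C=C(\C)COCC#CC | intermediate
10 | dimethyl[(1E,4S,5E,9E)-11-(but-2-yn-1-yloxy)-2,6,10-trimethyl-4-(triethylsilyloxy)undeca-1,5,9-trien-1-yl]alane | C[Al](C)/C=C(\C)C[C@H](O[Si](CC)(CC)CC)/C=C(\C)CC/C=C(\C)COCC#CC | intermediate
11 | lithium butyl(dimethyl)[(1E,4S,5E,9E)-11-(but-2-yn-1-yloxy)-2,6,10-trimethyl-4-(triethylsilyloxy)undeca-1,5,9-trien-1-yl]aluminate | [Li+].CCCC[Al-](C)(C)/C=C(\C)C[C@H](O[Si](CC)(CC)CC)/C=C(\C)CC/C=C(\C)COCC#CC | intermediate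
12 | (2E,5S,6E,10E)-12-(but-2-yn-1-yloxy)-3,7,11-trimethyl-5-[(triethylsilyl)oxy]dodeca-2,6,10-trien-1-ol | OC/C=C(\C)C[C@H](O[Si](CC)(CC)CC)/C=C(\C)CC/C=C(\C)COCC#CC | intermediate
13 | (2E,5S,6E,10E)-12-(but-2-yn-1-yloxy)-3,7,11-trimethyl-5-[(triethylsilyl)oxy]dodeca-2,6,10-trienal | O=C/C=C(\C)C[C@H](O[Si](CC)(CC)CC)/C=C(\C)CC/C=C(\C)COCC#CC | intermediate
14 | (4S,5E,8S,9E,13E)-15-(but-2-yn-1-yloxy)-6,10,14-trimethyl-8-[(triethylsilyl)oxy]pentadeca-5,9,13-trien-1-yn-4-ol | C#CC[C@H](O)/C=C(\C)C[C@H](O[Si](CC)(CC)CC)/C=C(\C)CC/C=C(\C)COCC#CC | intermediate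
15 | (4S,5E,8S,9E,13E)-15-(but-2-yn-1-yloxy)-4-[(tert-butyldimethylsilyl)oxy]-6,10,14-trimethyl-8-[(triethylsilyl)oxy]pentadeca-5,9,13-trien-1-yne | C#CC[C@H](O[Si](C)(C)C(C)(C)C)/C=C(\C)C[C@H](O[Si](CC)(CC)CC)/C=C(\C)CC/C=C(\C)COCC#CC | intermediate
16 | lithium acetylide of 15 | [Li]C#CC[C@H](O[Si](C)(C)C(C)(C)C)/C=C(\C)C[C@H](O[Si](CC)(CC)CC)/C=C(\C)CC/C=C(\C)COCC#CC | intermediate
17 | (5S,6E,9S,10E,14E)-16-(but-2-yn-1-yloxy)-5-[(tert-butyldimethylsilyl)oxy]-7,11,15-trimethyl-9-[(triethylsilyl)oxy]hexadeca-6,10,14-trien-2-yne | CC#CC[C@H](O[Si](C)(C)C(C)(C)C)/C=C(\C)C[C@H](O[Si](CC)(CC)CC)/C=C(\C)CC/C=C(\C)COCC#CC | intermediate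
18 | (6S,7E,10S,11E,15E)-6-[(tert-butyldimethylsilyl)oxy]-8,12,16-trimethyl-10-[(triethylsilyl)oxy]-1-oxacycloheptadeca-7,11,15-trien-3-yne | O1CC#CC[C@H](O[Si](C)(C)C(C)(C)C)/C=C(\C)C[C@H](O[Si](CC)(CC)CC)/C=C(\C)CC/C=C(\C)C1 | intermediate
19 | 2-lithio derivative of 18 (configurationally labile at C2) | O1C([Li])C#CC[C@H](O[Si](C)(C)C(C)(C)C)/C=C(\C)C[C@H](O[Si](CC)(CC)CC)/C=C(\C)CC/C=C(\C)C1 | intermediate
20 | (1R,2R,6S,7E,10S,11E)-6-[(tert-butyldimethylsilyl)oxy]-8,12-dimethyl-1-(prop-1-en-2-yl)-10-[(triethylsilyl)oxy]cyclotetradeca-7,11-dien-3-yn-2-ol | O[C@H]1C#CC[C@H](O[Si](C)(C)C(C)(C)C)/C=C(\C)C[C@H](O[Si](CC)(CC)CC)/C=C(\C)CC[C@@H]1C(C)=C | intermediate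
21 | (1S,2R,6S,7E,10S,11E)-6-[(tert-butyldimethylsilyl)oxy]-8,12-dimethyl-1-(2-methyloxiran-2-yl)-10-[(triethylsilyl)oxy]cyclotetradeca-7,11-dien-3-yn-2-ol (oxirane carbon undefined) | O[C@H]1C#CC[C@H](O[Si](C)(C)C(C)(C)C)/C=C(\C)C[C@H](O[Si](CC)(CC)CC)/C=C(\C)CC[C@@H]1C1(C)CO1 | intermediate
22 | (1R,2R,6S,7E,10S,11E)-6-[(tert-butyldimethylsilyl)oxy]-1-(3-hydroxyprop-1-en-2-yl)-8,12-dimethyl-10-[(triethylsilyl)oxy]cyclotetradeca-7,11-dien-3-yn-2-ol | O[C@H]1C#CC[C@H](O[Si](C)(C)C(C)(C)C)/C=C(\C)C[C@H](O[Si](CC)(CC)CC)/C=C(\C)CC[C@@H]1C(=C)CO | intermediate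
23 | sodium C4-alkenyl bis(2-methoxyethoxy)aluminate chelated through the C2 oxygen (primary alkoxide drawn as its sodium salt) | [Na+].[Na+].COCCO[Al-]1(OCCOC)O[C@H]2C=C1C[C@H](O[Si](C)(C)C(C)(C)C)/C=C(\C)C[C@H](O[Si](CC)(CC)CC)/C=C(\C)CC[C@@H]2C(=C)C[O-] | intermediate
24 | (1R,2R,3Z,6S,7E,10S,11E)-6-[(tert-butyldimethylsilyl)oxy]-1-(3-hydroxyprop-1-en-2-yl)-4-iodo-8,12-dimethyl-10-[(triethylsilyl)oxy]cyclotetradeca-3,7,11-trien-2-ol | O[C@H]1/C=C(\I)C[C@H](O[Si](C)(C)C(C)(C)C)/C=C(\C)C[C@H](O[Si](CC)(CC)CC)/C=C(\C)CC[C@@H]1C(=C)CO | intermediate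
25 | (1R,2S,3E,6S,7E,10S,11E)-6-[(tert-butyldimethylsilyl)oxy]-1-(3-hydroxyprop-1-en-2-yl)-4,8,12-trimethyl-10-[(triethylsilyl)oxy]cyclotetradeca-3,7,11-trien-2-ol | O[C@H]1/C=C(\C)C[C@H](O[Si](C)(C)C(C)(C)C)/C=C(\C)C[C@H](O[Si](CC)(CC)CC)/C=C(\C)CC[C@@H]1C(=C)CO | intermediate
26 | 2-[(1R,2S,3E,6S,7E,10S,11E)-6-[(tert-butyldimethylsilyl)oxy]-2-hydroxy-4,8,12-trimethyl-10-[(triethylsilyl)oxy]cyclotetradeca-3,7,11-trien-1-yl]prop-2-enal | O[C@H]1/C=C(\C)C[C@H](O[Si](C)(C)C(C)(C)C)/C=C(\C)C[C@H](O[Si](CC)(CC)CC)/C=C(\C)CC[C@@H]1C(=C)C=O | intermediate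
27 | lactol of 26 (16-hydroxy-16,2-epoxide, anomeric carbon undefined) | C=C1C(O)O[C@H]2/C=C(\C)C[C@H](O[Si](C)(C)C(C)(C)C)/C=C(\C)C[C@H](O[Si](CC)(CC)CC)/C=C(\C)CC[C@H]12 | intermediate
28 | (1R,2S,3E,6S,7E,10S,11E)-6-[(tert-butyldimethylsilyl)oxy]-10-[(triethylsilyl)oxy]cembra-3,7,11,15(17)-tetraen-16,2-olide | C=C1C(=O)O[C@H]2/C=C(\C)C[C@H](O[Si](C)(C)C(C)(C)C)/C=C(\C)C[C@H](O[Si](CC)(CC)CC)/C=C(\C)CC[C@H]12 | intermediate
29 | (1R,2S,3E,6S,7E,10S,11E)-6-[(tert-butyldimethylsilyl)oxy]-10-hydroxycembra-3,7,11,15(17)-tetraen-16,2-olide | C=C1C(=O)O[C@H]2/C=C(\C)C[C@H](O[Si](C)(C)C(C)(C)C)/C=C(\C)C[C@H](O)/C=C(\C)CC[C@H]12 | intermediate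
30 | (1R,2S,3E,6S,7E,10S,11E)-10-acetoxy-6-[(tert-butyldimethylsilyl)oxy]cembra-3,7,11,15(17)-tetraen-16,2-olide | C=C1C(=O)O[C@H]2/C=C(\C)C[C@H](O[Si](C)(C)C(C)(C)C)/C=C(\C)C[C@H](OC(C)=O)/C=C(\C)CC[C@H]12 | intermediate
31 | (1R,2S,3E,6S,7E,10S,11E)-10-acetoxy-6-hydroxycembra-3,7,11,15(17)-tetraen-16,2-olide (CNP0406430.1) | C=C1C(=O)O[C@H]2/C=C(\C)C[C@H](O)/C=C(\C)C[C@H](OC(C)=O)/C=C(\C)CC[C@H]12 | target

**Count.** Total steps: 21. Longest linear sequence: 21 steps (1 → 31).

**Steps most likely to fail**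

Step 13 (key step). The chiral amide may discriminate poorly between the two C2 hydrogens inside the flexible 17-membered ring, where the remote C6/C10 centres give no help, so both anti diastereomers would form. The ring may also force the alkynyl arm endo and erode the anti preference, or the lithiated ether may leak into a [1,2]-shift. Fallback: take the sigmatropic step out of the ring and let alkyne metathesis close the carbocycle directly. It sets out from 17, which is rearranged in the open chain (t-BuLi with a chiral bis(oxazoline) ligand, THF/hexane, −78 °C) to the open-chain anti homopropargylic alcohol F1; here the acyclic E → anti preference applies and diastereomers can be separated on a conformationally simple compound. Silylation (TMSCl, Et3N) gives the trimethylsilyl ether F2, ring-closing alkyne metathesis under the step-12 conditions gives the 14-membered cycloalkyne silyl ether F3, and K2CO3/MeOH removes the TMS group to come back to the route at 20.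

Step 14. The directed epoxidation of a 1,1-disubstituted homoallylic olefin may be slow, so that background epoxidation of the ring olefins or Lewis-acid-induced cyclisation of the epoxy alcohol to a tetrahydrofuran competes. Fallback: build the lactone by hydroboration and introduce the methylene last. It sets out from 20: Red-Al then I2 gives the iodoalkene F4, Negishi methylation gives the isopropenyl dienol F5, 9-BBN then H2O2/NaOH (selective for the 1,1-disubstituted olefin) gives the 1,4-diol F6, TEMPO/PhI(OAc)2 gives the α-methyl lactone F7, LDA then PhSeBr gives the α-phenylselanyl lactone F8, and H2O2 oxidation with syn-elimination towards the methyl group comes back to the route at 28.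

Step 7. The carboalumination may also engage the internal butynyl alkyne or the propargylic ether, and trapping of the alkenylalane with formaldehyde may be incomplete, leaving protonated olefin. Fallback: replace propargylation/carbometalation by a vinylogous Mukaiyama aldol, which installs C6–C9 with the (E)-methyl olefin and the C10 centre in one step. It sets out from 6: the silyl dienolate F9 (from methyl 3-methylbut-2-enoate, LDA, TBSCl) is added under SiCl4 and a chiral bisphosphoramide (antipode for Si-face attack, CH2Cl2, −78 °C) to give the δ-hydroxy enoate F10, TESCl/imidazole gives the silyl ether ester F11, and DIBAL-H (CH2Cl2, −78 °C) comes back to the route at 12.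

**Further compounds**

F1 | step 13 | (2E,5S,6E,9S,12R,13R)-9-[(tert-butyldimethylsilyl)oxy]-3,7-dimethyl-12-(prop-1-en-2-yl)-5-[(triethylsilyl)oxy]heptadeca-2,6-diene-... open-chain anti alcohol: CH3C≡C–CH(OH)–CH(isopropenyl)–(CH2)2–C(Me)=CH–CH(OTES)–CH2–C(Me)=CH–CH(OTBS)–CH2–C≡CCH3 | CC#C[C@H](O)[C@@H](C(C)=C)CC/C(C)=C/[C@@H](O[Si](CC)(CC)CC)C/C(C)=C/[C@@H](O[Si](C)(C)C(C)(C)C)CC#CC
F2 | step 13 | trimethylsilyl ether of F1 | CC#C[C@H](O[Si](C)(C)C)[C@@H](C(C)=C)CC/C(C)=C/[C@@H](O[Si](CC)(CC)CC)C/C(C)=C/[C@@H](O[Si](C)(C)C(C)(C)C)CC#CC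
F3 | step 13 | 2-O-trimethylsilyl ether of 20 | C[Si](C)(C)O[C@H]1C#CC[C@H](O[Si](C)(C)C(C)(C)C)/C=C(\C)C[C@H](O[Si](CC)(CC)CC)/C=C(\C)CC[C@@H]1C(C)=C
F4 | step 14 | (1R,2R,3Z,6S,7E,10S,11E)-6-[(tert-butyldimethylsilyl)oxy]-4-iodo-8,12-dimethyl-1-(prop-1-en-2-yl)-10-[(triethylsilyl)oxy]cyclotetradeca-3,7,11-trien-2-ol | O[C@H]1/C=C(\I)C[C@H](O[Si](C)(C)C(C)(C)C)/C=C(\C)C[C@H](O[Si](CC)(CC)CC)/C=C(\C)CC[C@@H]1C(C)=C
F5 | step 14 | (1R,2S,3E,6S,7E,10S,11E)-6-[(tert-butyldimethylsilyl)oxy]-4,8,12-trimethyl-1-(prop-1-en-2-yl)-10-[(triethylsilyl)oxy]cyclotetradeca-3,7,11-trien-2-ol | O[C@H]1/C=C(\C)C[C@H](O[Si](C)(C)C(C)(C)C)/C=C(\C)C[C@H](O[Si](CC)(CC)CC)/C=C(\C)CC[C@@H]1C(C)=C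
F6 | step 14 | 1-(1-hydroxypropan-2-yl) analogue of F5 (1,4-diol, epimers at C15) | O[C@H]1/C=C(\C)C[C@H](O[Si](C)(C)C(C)(C)C)/C=C(\C)C[C@H](O[Si](CC)(CC)CC)/C=C(\C)CC[C@@H]1C(C)CO
F7 | step 14 | 15,17-dihydro derivative of 28 (α-methyl lactone, epimers at C15) | CC1C(=O)O[C@H]2/C=C(\C)C[C@H](O[Si](C)(C)C(C)(C)C)/C=C(\C)C[C@H](O[Si](CC)(CC)CC)/C=C(\C)CC[C@H]12
F8 | step 14 | 15-(phenylselanyl) derivative of F7 | CC1([Se]c3ccccc3)C(=O)O[C@H]2/C=C(\C)C[C@H](O[Si](C)(C)C(C)(C)C)/C=C(\C)C[C@H](O[Si](CC)(CC)CC)/C=C(\C)CC[C@H]12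
F9 | step 7 | tert-butyl{[(1Z)-1-methoxy-3-methylbuta-1,3-dien-1-yl]oxy}dimethylsilane | C=C(C)/C=C(/OC)O[Si](C)(C)C(C)(C)C
F10 | step 7 | methyl (2E,5S,6E,10E)-12-(but-2-yn-1-yloxy)-5-hydroxy-3,7,11-trimethyldodeca-2,6,10-trienoate | COC(=O)/C=C(\C)C[C@H](O)/C=C(\C)CC/C=C(\C)COCC#CC
F11 | step 7 | methyl (2E,5S,6E,10E)-12-(but-2-yn-1-yloxy)-3,7,11-trimethyl-5-[(triethylsilyl)oxy]dodeca-2,6,10-trienoate | COC(=O)/C=C(\C)C[C@H](O[Si](CC)(CC)CC)/C=C(\C)CC/C=C(\C)COCC#CC
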